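**Plan**

- Numbering: C1 is the ester carbonyl, C2 the CH(CH3), C3–C6 the ring carbons (O2 on C3, O1 on C6), C7–C14 the chain (C9 ketone, C10 the methylidene-bearing carbon, C14 the carbinol).
- Enabling feature: C2 (on C3) and C7 (on C6) sit cis across the 1,2-dioxane (O1–O2–C3–C4–C5–C6), so they can be tied together as the C2=C7 alkene bridge of a 2,3-dioxabicyclo[2.2.2]oct-5-ene with bridgeheads C3 and C6. That bicycle is the singlet-oxygen adduct of 1,3-dimethylcyclohexa-1,3-diene.
- Retrosynthetic cuts: C10=CH2 and C7=C8 (two Horner–Wadsworth–Emmons olefinations on one bis-phosphonate; C10–C11 by alkylation), C1–C2 (methylenation of an acetyl group, then hydroboration), C2=C7 (ozonolysis), and C3–O2/C6–O1 ([4+2] with 1O2).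
- Forward order: diene, then the endoperoxide (the only ring of the target closes here), then ozonolytic opening of the carbocycle to a cis acetyl/formyl dioxane, then the C1–C3 ester arm, then the side chain joined at C7 (HWE, diimide, formaldehyde HWE).
- Stereochemistry: C3/C6 cis from the suprafacial cycloaddition; C2 from C3 by anti-selective 9-BBN hydroboration; absolute configuration from a lipase resolution of the primary alcohol.

Key step: step 2

Assumption: all intermediates from the cycloadduct up to the lipase step are racemic; names and SMILES show the enantiomer that is carried on.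
Assumption: the lipase from Burkholderia cepacia is taken to follow its empirical rule for primary alcohols with a methyl-bearing β-stereocentre (no oxygen on the stereocentre), i.e. to acetylate the (2R)-alcohol faster.
Assumption: tetraethyl (2-oxopropane-1,3-diyl)bis(phosphonate) is taken as a catalogue reagent.

**Route**

Step 1
Reactants: 1 3-methylcyclohex-2-en-1-one; 2 methyllithium
Product: 4 1,3-dimethylcyclohexa-1,3-diene, via 1,3-dimethylcyclohex-2-en-1-ol 3 (not isolated)
Conditions: MeLi, Et2O, −78 → 0 °C; then 5% aq. oxalic acid, rt; distil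
Reagents that add atoms: none
Why: 1,2-addition of the organolithium to the enone gives the tertiary allylic alcohol, and mild acid ionises it to the symmetrical 1,3-dimethylcyclohexenyl cation, whose E1 loss of a ring proton (acid-catalysed dehydration under equilibrating conditions) should favour the conjugated endocyclic diene over its exocyclic isomer.

Step 2
Reactants: 4 1,3-dimethylcyclohexa-1,3-diene; 5 dioxygen
Product: 6 (1R,4S)-1,5-dimethyl-2,3-dioxabicyclo[2.2.2]oct-5-ene (racemate)
Conditions: O2 (1 atm), tetraphenylporphyrin (cat.), CH2Cl2, visible light, −20 °C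
Reagents that add atoms: none
Why: Energy transfer from the excited porphyrin gives singlet oxygen, which adds as the 2π partner across the termini of the ring-locked s-cis diene in a concerted, suprafacial [4+2] cycloaddition, the closest precedent being the dye-sensitised endoperoxidation of 1,3-cyclohexadienes (α-terpinene to ascaridole). The step forms C3–O2 and C6–O1 together and so closes the 1,2-dioxane ring by cycloaddition, as the O–O bridge of a 2,3-dioxabicyclo[2.2.2]oct-5-ene whose alkene is C2=C7. The two new stereocentres, the bridgeheads C3 (H) and C6 (CH3), are fixed relative to each other by the bicycle itself, because both C–O bonds must form on the same face, so C2 and C7 are necessarily cis on the dioxane. The diene is achiral, so the product is racemic and the absolute configuration is left to step 6. The selectivity required is [4+2] over the ene reaction at the allylic methyl and methylene hydrogens, and it is secured by the cisoid geometry held by the six-membered ring, helped by low temperature and a non-polar solvent.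

Step 3
Reactants: 6 (1R,4S)-1,5-dimethyl-2,3-dioxabicyclo[2.2.2]oct-5-ene
Product: 8 1-[(3S,6R)-6-(dimethoxymethyl)-6-methyl-1,2-dioxan-3-yl]ethan-1-one (racemate), via 6-acetyl-3-methyl-1,2-dioxane-3-carbaldehyde 7 (not isolated)
Conditions: O3, CH2Cl2/MeOH, −78 °C; Me2S, −78 °C → rt; then HC(OMe)3, PPTS (cat.), rt
Reagents that add atoms: ozone, [O-][O+]=O; trimethyl orthoformate, COC(OC)OC
Why: Ozonolysis (Criegee cleavage with a dimethyl sulfide work-up that does not reduce dialkyl peroxides) should cut the only C=C so that C2 becomes an acetyl and C7 a formyl group, cis on the dioxane, and mild acid with orthoformate should acetalise only the aldehyde in the same flask because a methyl ketone ketalises far more slowly.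

Step 4
Reactants: 8 1-[(3S,6R)-6-(dimethoxymethyl)-6-methyl-1,2-dioxan-3-yl]ethan-1-one
Product: 9 (3R,6S)-3-(dimethoxymethyl)-3-methyl-6-(prop-1-en-2-yl)-1,2-dioxane (racemate)
Conditions: Tebbe reagent, pyridine (cat.), THF/PhMe, −40 → 0 °C
Reagents that add atoms: Tebbe reagent, C[Al-]1(C)C[Ti](C2C=CC=C2)(C2C=CC=C2)[Cl+]1
Why: Tebbe methylenation runs through a titanium methylidene by [2+2]/retro-[2+2] with no basic species present, so the ketone should be converted into the isopropenyl group (adding C1) before the C3–H, which is alpha to both the carbonyl and the peroxide, can be removed in a Kornblum–DeLaMare-type fragmentation.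

Step 5
Reactants: 9 (3R,6S)-3-(dimethoxymethyl)-3-methyl-6-(prop-1-en-2-yl)-1,2-dioxane
Product: 10 (2R)-2-[(3S,6R)-6-(dimethoxymethyl)-6-methyl-1,2-dioxan-3-yl]propan-1-ol (racemate)
Conditions: 9-BBN, THF, 0 °C → rt; then NaBO3·4H2O, H2O, rt
Reagents that add atoms: sodium perborate, [Na+].[Na+].O[B-]1(O)OO[B-](O)(O)OO1
Why: Hydroboration–oxidation of the 1,1-disubstituted alkene puts boron on C1 and hydrogen on C2, and the acyclic-stereocontrol model for bulky boranes and allylic ethers (C3–H eclipsing the alkene, ring C4 anti to the incoming borane, ring oxygen outside) predicts that C3 sets C2 in the 2,3-anti sense of the target, while perborate oxidises the C–B bond without strong base.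

Step 6
Reactants: 10 (2R)-2-[(3S,6R)-6-(dimethoxymethyl)-6-methyl-1,2-dioxan-3-yl]propan-1-ol (racemate)
Product: 11 (2R)-2-[(3S,6R)-6-(dimethoxymethyl)-6-methyl-1,2-dioxan-3-yl]propyl acetate
Conditions: lipase from Burkholderia cepacia (Amano PS), vinyl acetate, t-BuOMe, rt, stopped below half conversion; chromatography
Reagents that add atoms: vinyl acetate, C=COC(C)=O
Why: Lipase-catalysed irreversible transesterification is a kinetic resolution that should acetylate the (2R)-alcohol, the enantiomer with the configuration of the target, faster than its mirror image, so the acetate separated from the unreacted alcohol carries the absolute configuration of all three stereocentres.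

Step 7
Reactants: 11 (2R)-2-[(3S,6R)-6-(dimethoxymethyl)-6-methyl-1,2-dioxan-3-yl]propyl acetate
Product: 12 (2R)-2-[(3S,6R)-6-(dimethoxymethyl)-6-methyl-1,2-dioxan-3-yl]propan-1-ol (single enantiomer)
Conditions: K2CO3 (cat.), MeOH, 0 °C
Reagents that add atoms: none
Why: Carbonate-catalysed methanolysis (transesterification) should release the primary alcohol, and at this stage no carbonyl activates C3–H or C2–H, so the peroxide and the acetal should tolerate the mild base.

Step 8
Reactants: 12 (2R)-2-[(3S,6R)-6-(dimethoxymethyl)-6-methyl-1,2-dioxan-3-yl]propan-1-ol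
Product: 13 (2S)-2-[(3S,6R)-6-(dimethoxymethyl)-6-methyl-1,2-dioxan-3-yl]propanoic acid
Conditions: TEMPO (cat.), PhI(OAc)2, MeCN/pH 7 buffer, rt
Reagents that add atoms: water, O
Why: The oxoammonium (TEMPO) oxidation takes the primary alcohol through the aldehyde hydrate to the acid under near-neutral conditions, so C2 should not epimerise and the acetal and peroxide should survive (the C2 descriptor changes from R to S only because C1 gains priority).

Step 9
Reactants: 13 (2S)-2-[(3S,6R)-6-(dimethoxymethyl)-6-methyl-1,2-dioxan-3-yl]propanoic acid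
Product: 14 methyl (2S)-2-[(3S,6R)-6-(dimethoxymethyl)-6-methyl-1,2-dioxan-3-yl]propanoate
Conditions: TMSCHN2, PhMe/MeOH, 0 °C
Reagents that add atoms: trimethylsilyldiazomethane, C[Si](C)(C)C=[N+]=[N-]
Why: O-Methylation of the carboxylic acid by the diazoalkane is neutral, so no ester enolate forms that could epimerise C2 or open the β-peroxide by elimination.

Step 10
Reactants: 14 methyl (2S)-2-[(3S,6R)-6-(dimethoxymethyl)-6-methyl-1,2-dioxan-3-yl]propanoate
Product: 15 methyl (2S)-2-[(3S,6R)-6-formyl-6-methyl-1,2-dioxan-3-yl]propanoate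
Conditions: TFA/H2O, CHCl3, 0 °C → rt
Reagents that add atoms: water, O
Why: Acid-catalysed acetal hydrolysis should unmask the C7 aldehyde, which sits on the quaternary C6 and cannot epimerise, while the methyl ester and the dialkyl peroxide are stable to aqueous acid.

Step 11
Reactants: 16 ethyl 4-bromobutanoate; 17 methylmagnesium bromide
Product: 18 5-bromo-2-methylpentan-2-ol
Conditions: MeMgBr (2.2 equiv), Et2O, −20 → 0 °C; aq. NH4Cl
Reagents that add atoms: none
Why: Double Grignard addition to the ester gives the tertiary carbinol (C14 with both methyls), and below 0 °C the primary bromide is not displaced.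

Step 12
Reactants: 18 5-bromo-2-methylpentan-2-ol
Product: 19 [(5-bromo-2-methylpentan-2-yl)oxy]trimethylsilane
Conditions: TMSCl, imidazole, CH2Cl2, 0 °C → rt
Reagents that add atoms: chlorotrimethylsilane, C[Si](C)(C)Cl
Why: Silylation blocks the tertiary hydroxyl so that it cannot cyclise onto the bromide to a tetrahydrofuran under the basic alkylation that follows.

Step 13
Reactants: 19 [(5-bromo-2-methylpentan-2-yl)oxy]trimethylsilane; 20 tetraethyl (2-oxopropane-1,3-diyl)bis(phosphonate)
Product: 22 tetraethyl (7-hydroxy-7-methyl-2-oxooctane-1,3-diyl)bis(phosphonate) (racemate), via its O-trimethylsilyl ether 21 (not isolated)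
Conditions: 20 (excess), NaH, THF, 0 °C; n-BuLi, −40 °C; 19, −40 °C → rt; then 1 M HCl, THF, rt
Reagents that add atoms: none
Why: β-Ketophosphonate dianion alkylation should make the C10–C11 bond, because the Na/Li dianion of the symmetrical ketone reacts once at a terminal carbanion with the primary bromide and the resulting stabilised monoanion is not alkylated further, and the acidic work-up cleaves the trimethylsilyl ether.

Step 14
Reactants: 15 methyl (2S)-2-[(3S,6R)-6-formyl-6-methyl-1,2-dioxan-3-yl]propanoate; 22 tetraethyl (7-hydroxy-7-methyl-2-oxooctane-1,3-diyl)bis(phosphonate)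
Product: 23 methyl (2S)-2-[(3S,6R)-6-[(1E)-4-(diethoxyphosphoryl)-8-hydroxy-8-methyl-3-oxonon-1-en-1-yl]-6-methyl-1,2-dioxan-3-yl]propanoate (epimers at the phosphonate carbon)
Conditions: LiCl, i-Pr2NEt, MeCN, rt
Reagents that add atoms: none
Why: Horner–Wadsworth–Emmons olefination under LiCl/amine conditions should engage the more acidic and less hindered unsubstituted P–CH2–C=O carbon (C8) to give the E-enone, whereas the alkylated C10 phosphonate could only form a trisubstituted alkene with this neopentyl aldehyde and is kept for step 16; the base is too weak to enolise the ester.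

Step 15
Reactants: 23 methyl (2S)-2-[(3S,6R)-6-[(1E)-4-(diethoxyphosphoryl)-8-hydroxy-8-methyl-3-oxonon-1-en-1-yl]-6-methyl-1,2-dioxan-3-yl]propanoate
Product: 24 methyl (2S)-2-[(3S,6R)-6-[4-(diethoxyphosphoryl)-8-hydroxy-8-methyl-3-oxononyl]-6-methyl-1,2-dioxan-3-yl]propanoate (epimers at the phosphonate carbon)
Conditions: KO2CN=NCO2K, AcOH, MeOH/CH2Cl2, 0 °C → rt (repeated charges)
Reagents that add atoms: none
Why: Diimide reduction transfers H2 concertedly to the disubstituted C7=C8 bond and should leave the O–O bond, both carbonyls and the phosphonate untouched, which a metal-catalysed hydrogenation would not.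

Step 16
Reactants: 24 methyl (2S)-2-[(3S,6R)-6-[4-(diethoxyphosphoryl)-8-hydroxy-8-methyl-3-oxononyl]-6-methyl-1,2-dioxan-3-yl]propanoate
Product: 25 aikupikoxide D
Conditions: 37% aq. HCHO, K2CO3, THF/H2O, 0 °C → rt
Reagents that add atoms: formaldehyde, C=O
Why: Horner–Wadsworth–Emmons olefination of the α-alkyl β-ketophosphonate with aqueous formaldehyde should place the methylidene on C10 and nowhere else, because the phosphonate marks that carbon, and carbonate is too weak to enolise the ester or open the peroxide.

**Compound list**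

1 | 3-methylcyclohex-2-en-1-one | CC1=CC(=O)CCC1 | starting material
2 | methyllithium | [Li]C | starting material
3 | 1,3-dimethylcyclohex-2-en-1-ol (racemate, not isolated) | CC1=CC(C)(O)CCC1 | intermediate
4 | 1,3-dimethylcyclohexa-1,3-diene | CC1=CC(C)=CCC1 | intermediate
5 | dioxygen (used as singlet oxygen) | O=O | starting material
6 | (1R,4S)-1,5-dimethyl-2,3-dioxabicyclo[2.2.2]oct-5-ene (racemate) | CC1=C[C@@]2(C)CC[C@@H]1OO2 | intermediate
7 | (3R,6S)-6-acetyl-3-methyl-1,2-dioxane-3-carbaldehyde (racemate, not isolated) | O=C[C@@]1(C)CC[C@@H](C(C)=O)OO1 | intermediate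
8 | 1-[(3S,6R)-6-(dimethoxymethyl)-6-methyl-1,2-dioxan-3-yl]ethan-1-one (racemate) | COC(OC)[C@@]1(C)CC[C@@H](C(C)=O)OO1 | intermediate
9 | (3R,6S)-3-(dimethoxymethyl)-3-methyl-6-(prop-1-en-2-yl)-1,2-dioxane (racemate) | COC(OC)[C@@]1(C)CC[C@@H](C(C)=C)OO1 | intermediate
10 | (2R)-2-[(3S,6R)-6-(dimethoxymethyl)-6-methyl-1,2-dioxan-3-yl]propan-1-ol (racemate) | COC(OC)[C@@]1(C)CC[C@@H]([C@H](C)CO)OO1 | intermediate
11 | (2R)-2-[(3S,6R)-6-(dimethoxymethyl)-6-methyl-1,2-dioxan-3-yl]propyl acetate | COC(OC)[C@@]1(C)CC[C@@H]([C@H](C)COC(C)=O)OO1 | intermediate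
12 | (2R)-2-[(3S,6R)-6-(dimethoxymethyl)-6-methyl-1,2-dioxan-3-yl]propan-1-ol (single enantiomer) | COC(OC)[C@@]1(C)CC[C@@H]([C@H](C)CO)OO1 | intermediate
13 | (2S)-2-[(3S,6R)-6-(dimethoxymethyl)-6-methyl-1,2-dioxan-3-yl]propanoic acid | COC(OC)[C@@]1(C)CC[C@@H]([C@H](C)C(=O)O)OO1 | intermediate
14 | methyl (2S)-2-[(3S,6R)-6-(dimethoxymethyl)-6-methyl-1,2-dioxan-3-yl]propanoate | COC(OC)[C@@]1(C)CC[C@@H]([C@H](C)C(=O)OC)OO1 | intermediate
15 | methyl (2S)-2-[(3S,6R)-6-formyl-6-methyl-1,2-dioxan-3-yl]propanoate | O=C[C@@]1(C)CC[C@@H]([C@H](C)C(=O)OC)OO1 | intermediate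
16 | ethyl 4-bromobutanoate | CCOC(=O)CCCBr | starting material
17 | methylmagnesium bromide | C[Mg]Br | starting material
18 | 5-bromo-2-methylpentan-2-ol | CC(C)(O)CCCBr | intermediate
19 | [(5-bromo-2-methylpentan-2-yl)oxy]trimethylsilane | CC(C)(CCCBr)O[Si](C)(C)C | intermediate
20 | tetraethyl (2-oxopropane-1,3-diyl)bis(phosphonate) | CCOP(=O)(OCC)CC(=O)CP(=O)(OCC)OCC | starting material
21 | tetraethyl {7-methyl-2-oxo-7-[(trimethylsilyl)oxy]octane-1,3-diyl}bis(phosphonate) (racemate, not isolated) | CCOP(=O)(OCC)CC(=O)C(CCCC(C)(C)O[Si](C)(C)C)P(=O)(OCC)OCC | intermediate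
22 | tetraethyl (7-hydroxy-7-methyl-2-oxooctane-1,3-diyl)bis(phosphonate) (racemate) | CCOP(=O)(OCC)CC(=O)C(CCCC(C)(C)O)P(=O)(OCC)OCC | intermediate
23 | methyl (2S)-2-[(3S,6R)-6-[(1E)-4-(diethoxyphosphoryl)-8-hydroxy-8-methyl-3-oxonon-1-en-1-yl]-6-methyl-1,2-dioxan-3-yl]propanoate (epimers at the phosphonate carbon) | CCOP(=O)(OCC)C(CCCC(C)(C)O)C(=O)/C=C/[C@@]1(C)CC[C@@H]([C@H](C)C(=O)OC)OO1 | intermediate
24 | methyl (2S)-2-[(3S,6R)-6-[4-(diethoxyphosphoryl)-8-hydroxy-8-methyl-3-oxononyl]-6-methyl-1,2-dioxan-3-yl]propanoate (epimers at the phosphonate carbon) | CCOP(=O)(OCC)C(CCCC(C)(C)O)C(=O)CC[C@@]1(C)CC[C@@H]([C@H](C)C(=O)OC)OO1 | intermediate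
25 | aikupikoxide D, methyl (2S)-2-[(3S,6R)-6-(8-hydroxy-8-methyl-4-methylidene-3-oxononyl)-6-methyl-1,2-dioxan-3-yl]propanoate | C=C(CCCC(C)(C)O)C(=O)CC[C@@]1(C)CC[C@@H]([C@H](C)C(=O)OC)OO1 | target

**Step count**

Total: 16 steps. Longest linear sequence: 13 steps (steps 1–10, then 14–16, from 3-methylcyclohex-2-en-1-one); steps 11–13 make the bis-phosphonate linchpin.

**Steps most likely to fail, with fallbacks**

Step 4. During the methylenation the titanium/aluminium reagent may cleave the O–O bond, or the acetyl dioxane may fragment by loss of the C3–H before the carbonyl has reacted. The fallback sets out from 8 and is a two-stage Peterson olefination. (Trimethylsilyl)methylmagnesium chloride premixed with anhydrous CeCl3 in THF at −78 °C, a weakly basic organocerium, should add to the ketone and give 2-[(3S,6R)-6-(dimethoxymethyl)-6-methyl-1,2-dioxan-3-yl]-1-(trimethylsilyl)propan-2-ol F1 (carbinol epimers are immaterial). Acid-promoted anti-elimination with catalytic camphorsulfonic acid in methanol, a solvent that keeps the dimethyl acetal intact, should then give the alkene and return to the route at 9.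

Step 6. The enzyme may discriminate too weakly between the enantiomers, or prefer the other one, so that the acetate is not obtained enantiopure. The fallback sets out from 10 and resolves through covalent diastereomers. Acylation with (1S)-(−)-camphanic chloride (pyridine, DMAP, CH2Cl2) should give (2R)-2-[(3S,6R)-6-(dimethoxymethyl)-6-methyl-1,2-dioxan-3-yl]propyl (1S,4R)-camphanate F2 together with its diastereomer (2S)-2-[(3R,6S)-6-(dimethoxymethyl)-6-methyl-1,2-dioxan-3-yl]propyl (1S,4R)-camphanate F3. These would be separated by chromatography or crystallisation, and methanolysis of F2 (K2CO3, MeOH) returns to the route at 12.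

Step 14. Olefination may occur in part at the alkylated phosphonate carbon, or addition to the neopentyl aldehyde may be so slow that the aldehyde decomposes. The fallback sets out from 15 and uses the symmetrical reagent 20 in excess under the same LiCl/amine conditions, where both phosphonate carbons are equivalent. It should give methyl (2S)-2-[(3S,6R)-6-[(1E)-4-(diethoxyphosphoryl)-3-oxobut-1-en-1-yl]-6-methyl-1,2-dioxan-3-yl]propanoate F4. Diimide reduction gives methyl (2S)-2-[(3S,6R)-6-[4-(diethoxyphosphoryl)-3-oxobutyl]-6-methyl-1,2-dioxan-3-yl]propanoate F5. Its sodium enolate (one equivalent of NaH, NaI, DMF) is then alkylated at C10 with bromide 19 to give methyl (2S)-2-[(3S,6R)-6-{4-(diethoxyphosphoryl)-8-methyl-3-oxo-8-[(trimethylsilyl)oxy]nonyl}-6-methyl-1,2-dioxan-3-yl]propanoate F6. Mild acid (citric acid, MeOH) removes the silyl group and returns to the route at 24.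

**Further compounds**

F1 | step 4 | 2-[(3S,6R)-6-(dimethoxymethyl)-6-methyl-1,2-dioxan-3-yl]-1-(trimethylsilyl)propan-2-ol | COC(OC)[C@@]1(C)CC[C@@H](C(C)(O)C[Si](C)(C)C)OO1
F2 | step 6 | (2R)-2-[(3S,6R)-6-(dimethoxymethyl)-6-methyl-1,2-dioxan-3-yl]propyl (1S,4R)-camphanate | COC(OC)[C@@]1(C)CC[C@@H]([C@H](C)COC(=O)[C@@]23CC[C@@](C)(C(=O)O2)C3(C)C)OO1
F3 | step 6 | (2S)-2-[(3R,6S)-6-(dimethoxymethyl)-6-methyl-1,2-dioxan-3-yl]propyl (1S,4R)-camphanate | COC(OC)[C@]1(C)CC[C@H]([C@@H](C)COC(=O)[C@@]23CC[C@@](C)(C(=O)O2)C3(C)C)OO1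
F4 | step 14 | methyl (2S)-2-[(3S,6R)-6-[(1E)-4-(diethoxyphosphoryl)-3-oxobut-1-en-1-yl]-6-methyl-1,2-dioxan-3-yl]propanoate | CCOP(=O)(OCC)CC(=O)/C=C/[C@@]1(C)CC[C@@H]([C@H](C)C(=O)OC)OO1
F5 | step 14 | methyl (2S)-2-[(3S,6R)-6-[4-(diethoxyphosphoryl)-3-oxobutyl]-6-methyl-1,2-dioxan-3-yl]propanoate | CCOP(=O)(OCC)CC(=O)CC[C@@]1(C)CC[C@@H]([C@H](C)C(=O)OC)OO1
F6 | step 14 | methyl (2S)-2-[(3S,6R)-6-{4-(diethoxyphosphoryl)-8-methyl-3-oxo-8-[(trimethylsilyl)oxy]nonyl}-6-methyl-1,2-dioxan-3-yl]propanoate | CCOP(=O)(OCC)C(CCCC(C)(C)O[Si](C)(C)C)C(=O)CC[C@@]1(C)CC[C@@H]([C@H](C)C(=O)OC)OO1
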